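**Retrosynthetic overview**

1. The target (cyclohexene numbering: C1 carries ring C, C2=C3 with the methyl on C3, C4 is CH2, C5 carries ring B, C6 carries the ring-A aroyl group) comes from one non-acidic removal of three O-allyl and three O-acetyl groups.
2. The cyclohexene, the only ring made in the route, is cut at C4–C5 and C1–C6 into a 2'-hydroxychalcone (rings A and B) and an aryl 3-methylbutadiene that already carries the second chalcone (rings C and D).
3. These are joined by an enantioselective, electron-catalysed radical-anion [4+2] instead of a thermal Diels–Alder reaction: the chalcone ketyl β-radical attacks the diene CH2 (C4–C5), then the allyl radical closes on the enolate (C1–C6).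
4. The diene partner comes from a Heck coupling of isoprene with a 3'-iodochalcone triacetate, itself from an acid aldol of 3-iodo-2,4-dihydroxyacetophenone with 4-hydroxybenzaldehyde (from p-cresol); the chalcone partner comes from a Claisen–Schmidt condensation of O-allylated 3-prenyl-2,4-dihydroxyacetophenone with 2,4-bis(allyloxy)benzaldehyde.
5. Both acetophenones come from one acylation of resorcinol; all four benzene rings are bought as resorcinol or p-cresol, and the cyclohexene is formed in the penultimate step.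

Assumption: the target is taken exactly as the SMILES defines it, the (1S,5S,6R) adduct with the aroyl group cis to ring C and trans to ring B, and the ligand enantiomer that gives this sense of induction in step 12 is assigned by a test reaction.

**Route**

Step 1
Reactants: 1 resorcinol; 2 acetic acid
Product: 3 1-(2,4-dihydroxyphenyl)ethanone
Conditions: ZnCl2 (1.5 equiv), neat AcOH, 140 °C
Reagents that add atoms: none
Why: Nencki reaction (ZnCl2-mediated Friedel–Crafts C-acylation of a phenol by a carboxylic acid) goes to C4, which is ortho/para to both hydroxyls, and the product is held as a chelate.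

Step 2
Reactants: 3 1-(2,4-dihydroxyphenyl)ethanone; 4 prenyl bromide
Product: 5 1-[2,4-dihydroxy-3-(3-methylbut-2-en-1-yl)phenyl]ethanone
Conditions: KOH (10% aq.), 0 °C → rt
Reagents that add atoms: none
Why: C-alkylation of the ambident phenoxide in water (phenoxide C-prenylation) favours carbon over oxygen and the doubly activated C3 between the two oxygens; the 3-prenyl isomer is separated from minor 5-prenyl and O-prenyl products.

Step 3
Reactants: 5 1-[2,4-dihydroxy-3-(3-methylbut-2-en-1-yl)phenyl]ethanone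
Product: 6 1-[2-hydroxy-3-(3-methylbut-2-en-1-yl)-4-(prop-2-en-1-yloxy)phenyl]ethanone
Conditions: allyl bromide (1.1 equiv), K2CO3, acetone, reflux
Reagents that add atoms: allyl bromide C=CCBr
Why: Williamson etherification is selective for the 4-OH because the 2-OH is locked in a hydrogen bond to the ketone.

Step 4
Reactants: 1 resorcinol
Product: 8 2,4-dihydroxybenzaldehyde, via iminium chloride 7 (not isolated)
Conditions: POCl3, DMF, MeCN, −15 °C → rt; then H2O, 50 °C
Reagents that add atoms: N,N-dimethylformamide CN(C)C=O; water O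
Why: Vilsmeier–Haack formylation attacks resorcinol at C4 and the iminium salt is hydrolysed in the same pot.

Step 5
Reactants: 8 2,4-dihydroxybenzaldehyde
Product: 9 2,4-bis(prop-2-en-1-yloxy)benzaldehyde
Conditions: allyl bromide (2.5 equiv), K2CO3, DMF, 60 °C
Reagents that add atoms: allyl bromide C=CCBr
Why: Williamson etherification in DMF with heating also alkylates the chelated 2-OH, which must be capped so that the later chalcone cannot close to a flavylium or chromene.

Step 6
Reactants: 6 1-[2-hydroxy-3-(3-methylbut-2-en-1-yl)-4-(prop-2-en-1-yloxy)phenyl]ethanone; 9 2,4-bis(prop-2-en-1-yloxy)benzaldehyde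
Product: 11 (2E)-3-[2,4-bis(prop-2-en-1-yloxy)phenyl]-1-[2-hydroxy-3-(3-methylbut-2-en-1-yl)-4-(prop-2-en-1-yloxy)phenyl]prop-2-en-1-one, via β-hydroxy ketone 10 (not isolated)
Conditions: KOH (50% aq.), EtOH, rt, 48 h
Reagents that add atoms: none
Why: Claisen–Schmidt condensation (aldol addition then E1cB dehydration) gives the thermodynamically favoured (E)-enone; allyl ethers and the prenyl group are stable to base and the 2'-OH stays free for later chelation.

Step 7
Reactants: 3 1-(2,4-dihydroxyphenyl)ethanone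
Product: 12 1-(2,4-dihydroxy-3-iodophenyl)ethanone
Conditions: I2 (0.4 equiv), HIO3 (0.2 equiv), EtOH/H2O, 35 °C
Reagents that add atoms: iodine II; iodic acid OI(=O)=O
Why: Electrophilic aromatic iodination goes to C3, flanked by both hydroxyls, and stops at mono-iodination because the acyl group deactivates the ring; iodic acid reoxidises iodide so all iodine is used.

Step 8
Reactants: 13 p-cresol
Product: 14 4-hydroxybenzaldehyde
Conditions: O2 (1 atm), CoCl2 (2 mol %), NaOH, MeOH, 60 °C
Reagents that add atoms: dioxygen O=O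
Why: Cobalt-catalysed aerobic benzylic oxidation of the p-cresolate runs through the p-quinone methide and its methanol adduct to the aldehyde, whose phenoxide resists further oxidation.

Step 9
Reactants: 12 1-(2,4-dihydroxy-3-iodophenyl)ethanone; 14 4-hydroxybenzaldehyde
Product: 16 (2E)-1-(2,4-dihydroxy-3-iodophenyl)-3-(4-hydroxyphenyl)prop-2-en-1-one, via β-hydroxy ketone 15 (not isolated)
Conditions: dry HCl, EtOH, 0 °C → rt
Reagents that add atoms: none
Why: Acid-catalysed Claisen–Schmidt condensation tolerates free phenols, so no protecting group is needed, and gives the (E)-enone; the acyl-deactivated iodoarene survives the mild acid.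

Step 10
Reactants: 16 (2E)-1-(2,4-dihydroxy-3-iodophenyl)-3-(4-hydroxyphenyl)prop-2-en-1-one
Product: 17 4-[(1E)-3-[2,4-bis(acetyloxy)-3-iodophenyl]-3-oxoprop-1-en-1-yl]phenyl acetate
Conditions: Ac2O (5 equiv), pyridine, 4-(dimethylamino)pyridine (cat.), rt
Reagents that add atoms: acetic anhydride CC(=O)OC(C)=O
Why: Nucleophile-catalysed O-acetylation caps all three phenols, which prevents phenol–palladium heteroannulation in the Heck step, chromene formation of the diene, and Lewis-acid chelation of this chalcone in the key step.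

Step 11
Reactants: 17 4-[(1E)-3-[2,4-bis(acetyloxy)-3-iodophenyl]-3-oxoprop-1-en-1-yl]phenyl acetate; 18 isoprene
Product: 19 4-[(1E)-3-{2,4-bis(acetyloxy)-3-[(1E)-3-methylbuta-1,3-dien-1-yl]phenyl}-3-oxoprop-1-en-1-yl]phenyl acetate
Conditions: isoprene (10 equiv), Pd(OAc)2 (5 mol %), n-Bu4NCl, NaHCO3, DMF, 70 °C, sealed tube
Reagents that add atoms: none
Why: Mizoroki–Heck reaction under phosphine-free conditions: the arylpalladium adds to the unsubstituted vinyl end of isoprene and β-hydride elimination gives the (E)-1-aryl-3-methylbuta-1,3-diene; aryl acetates tolerate the mild base.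

Step 12
Reactants: 11 (2E)-3-[2,4-bis(prop-2-en-1-yloxy)phenyl]-1-[2-hydroxy-3-(3-methylbut-2-en-1-yl)-4-(prop-2-en-1-yloxy)phenyl]prop-2-en-1-one; 19 4-[(1E)-3-{2,4-bis(acetyloxy)-3-[(1E)-3-methylbuta-1,3-dien-1-yl]phenyl}-3-oxoprop-1-en-1-yl]phenyl acetate
Product: 20 4-[(1E)-3-{2,4-bis(acetyloxy)-3-[(1S,5S,6R)-5-[2,4-bis(prop-2-en-1-yloxy)phenyl]-6-[2-hydroxy-3-(3-methylbut-2-en-1-yl)-4-(prop-2-en-1-yloxy)benzoyl]-3-methylcyclohex-2-en-1-yl]phenyl}-3-oxoprop-1-en-1-yl]phenyl acetate
Conditions: Ru(bpz)3(PF6)2 (2 mol %; bpz = 2,2'-bipyrazine), Gd(OTf)3 (10 mol %), 2,6-bis(4-tert-butyl-4,5-dihydro-1,3-oxazol-2-yl)pyridine (t-Bu-PyBox, 20 mol %, with the enantiomer chosen for the drawn configuration of 20), i-Pr2NEt (3 equiv), 19 (2 equiv), MeCN, blue LEDs, −20 °C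
Reagents that add atoms: none
Why: Proposed new method: the amine-quenched photocatalyst gives one electron only to the Gd(OTf)3/PyBox chelate of 11 (19 has no free phenol to chelate and its enone lies beyond the reducing power of reduced Ru(bpz)3, about −0.8 V vs SCE), the β-carbon of the resulting ketyl radical anion adds from the open face of the chiral pocket to the CH2 end of the s-cis diene (C4–C5 bond, sets C5), and the aryl-stabilised allyl radical then closes on the gadolinium enolate carbon anti to ring B and stacked under the chelate (endo-like; C1–C6 bond, sets C6 trans to C5 and C1 cis to C6) before the product ketyl passes the electron on, so the whole is a radical-anion Diels–Alder (formal [4+2]) reaction; the closest known reaction type is the chiral-Lewis-acid/photoredox radical-anion cycloaddition of aryl ketones with alkenes and dienes ([2+2] of aryl enones, [3+2] of aryl cyclopropyl ketones), and a hole-catalysed (radical-cation) variant is avoided because it would bond the chalcone α-carbon to the diene CH2 and give the regioisomer.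

Step 13
Reactants: 20 4-[(1E)-3-{2,4-bis(acetyloxy)-3-[(1S,5S,6R)-5-[2,4-bis(prop-2-en-1-yloxy)phenyl]-6-[2-hydroxy-3-(3-methylbut-2-en-1-yl)-4-(prop-2-en-1-yloxy)benzoyl]-3-methylcyclohex-2-en-1-yl]phenyl}-3-oxoprop-1-en-1-yl]phenyl acetate
Product: 21 (2E)-1-{3-[(1S,5S,6R)-6-[2,4-dihydroxy-3-(3-methylbut-2-en-1-yl)benzoyl]-5-(2,4-dihydroxyphenyl)-3-methylcyclohex-2-en-1-yl]-2,4-dihydroxyphenyl}-3-(4-hydroxyphenyl)prop-2-en-1-one
Conditions: Pd(PPh3)4 (5 mol %), morpholine (40 equiv), THF, rt → 40 °C
Reagents that add atoms: none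
Why: Zerovalent palladium ionises the three aryl allyl ethers and morpholine takes the allyl groups (Tsuji–Trost allyl transfer) while also aminolysing the three aryl acetates, all without acid, so the prenyl group, the cis-disposed phenol/ketone pair (prone to ketal formation) and the epimerisable C6 centre are left untouched.

**Compound list**

1 | resorcinol (benzene-1,3-diol) | Oc1cccc(O)c1 | starting material
2 | acetic acid | CC(=O)O | starting material
3 | 1-(2,4-dihydroxyphenyl)ethanone | CC(=O)c1ccc(O)cc1O | intermediate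
4 | prenyl bromide (1-bromo-3-methylbut-2-ene) | CC(C)=CCBr | starting material
5 | 1-[2,4-dihydroxy-3-(3-methylbut-2-en-1-yl)phenyl]ethanone | CC(=O)c1ccc(O)c(CC=C(C)C)c1O | intermediate
6 | 1-[2-hydroxy-3-(3-methylbut-2-en-1-yl)-4-(prop-2-en-1-yloxy)phenyl]ethanone | CC(=O)c1ccc(OCC=C)c(CC=C(C)C)c1O | intermediate
7 | (2,4-dihydroxybenzylidene)dimethylammonium chloride | C[N+](C)=Cc1ccc(O)cc1O.[Cl-] | intermediate
8 | 2,4-dihydroxybenzaldehyde | O=Cc1ccc(O)cc1O | intermediate
9 | 2,4-bis(prop-2-en-1-yloxy)benzaldehyde | O=Cc1ccc(OCC=C)cc1OCC=C | intermediate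
10 | 3-[2,4-bis(prop-2-en-1-yloxy)phenyl]-3-hydroxy-1-[2-hydroxy-3-(3-methylbut-2-en-1-yl)-4-(prop-2-en-1-yloxy)phenyl]propan-1-one (racemic aldol) | CC(C)=CCc1c(OCC=C)ccc(C(=O)CC(O)c2ccc(OCC=C)cc2OCC=C)c1O | intermediate
11 | (2E)-3-[2,4-bis(prop-2-en-1-yloxy)phenyl]-1-[2-hydroxy-3-(3-methylbut-2-en-1-yl)-4-(prop-2-en-1-yloxy)phenyl]prop-2-en-1-one | CC(C)=CCc1c(OCC=C)ccc(C(=O)/C=C/c2ccc(OCC=C)cc2OCC=C)c1O | intermediate
12 | 1-(2,4-dihydroxy-3-iodophenyl)ethanone | CC(=O)c1ccc(O)c(I)c1O | intermediate
13 | p-cresol (4-methylphenol) | Cc1ccc(O)cc1 | starting material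
14 | 4-hydroxybenzaldehyde | O=Cc1ccc(O)cc1 | intermediate
15 | 1-(2,4-dihydroxy-3-iodophenyl)-3-hydroxy-3-(4-hydroxyphenyl)propan-1-one (racemic aldol) | O=C(CC(O)c1ccc(O)cc1)c1ccc(O)c(I)c1O | intermediate
16 | (2E)-1-(2,4-dihydroxy-3-iodophenyl)-3-(4-hydroxyphenyl)prop-2-en-1-one | O=C(/C=C/c1ccc(O)cc1)c1ccc(O)c(I)c1O | intermediate
17 | 4-[(1E)-3-[2,4-bis(acetyloxy)-3-iodophenyl]-3-oxoprop-1-en-1-yl]phenyl acetate | CC(=O)Oc1ccc(/C=C/C(=O)c2ccc(OC(C)=O)c(I)c2OC(C)=O)cc1 | intermediate
18 | isoprene (2-methylbuta-1,3-diene) | CC(=C)C=C | starting material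
19 | 4-[(1E)-3-{2,4-bis(acetyloxy)-3-[(1E)-3-methylbuta-1,3-dien-1-yl]phenyl}-3-oxoprop-1-en-1-yl]phenyl acetate | CC(=O)Oc1ccc(/C=C/C(=O)c2ccc(OC(C)=O)c(/C=C/C(C)=C)c2OC(C)=O)cc1 | intermediate
20 | 4-[(1E)-3-{2,4-bis(acetyloxy)-3-[(1S,5S,6R)-5-[2,4-bis(prop-2-en-1-yloxy)phenyl]-6-[2-hydroxy-3-(3-methylbut-2-en-1-yl)-4-(prop-2-en-1-yloxy)benzoyl]-3-methylcyclohex-2-en-1-yl]phenyl}-3-oxoprop-1-en-1-yl]phenyl acetate | CC(C)=CCc1c(OCC=C)ccc(C(=O)[C@H]2[C@@H](c3c(OC(C)=O)ccc(C(=O)/C=C/c4ccc(OC(C)=O)cc4)c3OC(C)=O)C=C(C)C[C@@H]2c2ccc(OCC=C)cc2OCC=C)c1O | intermediate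
21 | (2E)-1-{3-[(1S,5S,6R)-6-[2,4-dihydroxy-3-(3-methylbut-2-en-1-yl)benzoyl]-5-(2,4-dihydroxyphenyl)-3-methylcyclohex-2-en-1-yl]-2,4-dihydroxyphenyl}-3-(4-hydroxyphenyl)prop-2-en-1-one (CNP0283121.1) | CC(C)=CCc1c(O)ccc(C(=O)[C@H]2[C@@H](c3c(O)ccc(C(=O)/C=C/c4ccc(O)cc4)c3O)C=C(C)C[C@@H]2c2ccc(O)cc2O)c1O | target

**Step count and risk**

Total step count: 13. Longest linear sequence: 7 steps (1 → 3 → 12 → 16 → 17 → 19 → 20 → 21, that is steps 1, 7, 9, 10, 11, 12 and 13).

The step most likely to fail is step 12. The stabilised radical anion may add to the diene too slowly and be lost to reductive dimerisation or hydrogenation of 11. Adducts of the s-trans diene cannot close to the six-membered ring and may give a vinylcyclobutane. The endo/exo ratio and the enantioselectivity are unproven. The fallback sets out from 11 and 19 and comes back at 20. The union is run as a silver-nanoparticle electron-transfer cycloaddition (Ag nanoparticles on SiO2, CH2Cl2, 50 °C), in which the silver-bound phenoxide of 11 is oxidised by one electron, the radical adds to the diene, and the electron is returned. This oxidative radical manifold is established for cis,trans adducts of 2'-hydroxychalcones but gives no absolute control. Compound 20 therefore forms together with its mirror image, the (1R,5R,6S)-adduct F4, and the two are separated by preparative HPLC on a chiral stationary phase.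

The second is step 11. Isoprene can also be arylated at its methyl-substituted end, giving the 2-methyl diene isomer, and the hindered iodide may couple slowly. The fallback sets out from 17 and comes back at 19. A Heck reaction with 2-methylbut-3-en-2-ol (Pd(OAc)2, n-Bu4NCl, NaHCO3, DMF, 70 °C), an olefin that can give only one regioisomer, leads to the tertiary allylic alcohol 4-[(1E)-3-{2,4-bis(acetyloxy)-3-[(1E)-3-hydroxy-3-methylbut-1-en-1-yl]phenyl}-3-oxoprop-1-en-1-yl]phenyl acetate F3. Acid-catalysed dehydration (pyridinium p-toluenesulfonate, cat., toluene, 80 °C) then gives 19.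

The third is step 2. Direct C-prenylation gives the 3-prenyl isomer in only modest yield beside 5-prenyl, diprenyl and O-prenyl products. The fallback sets out from 3 and comes back at 5. The 4-OH is alkylated with 3-chloro-3-methylbut-1-yne (K2CO3, KI, CuI cat., acetone, reflux) to the propargyl ether 1-{2-hydroxy-4-[(2-methylbut-3-yn-2-yl)oxy]phenyl}ethanone F1. Semihydrogenation (H2, Pd/CaCO3 poisoned with Pb(OAc)2, quinoline, EtOAc) gives the 1,1-dimethylallyl ether 1-{2-hydroxy-4-[(2-methylbut-3-en-2-yl)oxy]phenyl}ethanone F2. An aromatic Claisen rearrangement (PhNEt2, 130 °C) then delivers the prenyl group to C3, the ortho position favoured by the chelated ketone, and gives 5.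

Further compounds

F1 | step 2 | 1-{2-hydroxy-4-[(2-methylbut-3-yn-2-yl)oxy]phenyl}ethanone | CC(=O)c1ccc(OC(C)(C)C#C)cc1O
F2 | step 2 | 1-{2-hydroxy-4-[(2-methylbut-3-en-2-yl)oxy]phenyl}ethanone | CC(=O)c1ccc(OC(C)(C)C=C)cc1O
F3 | step 11 | 4-[(1E)-3-{2,4-bis(acetyloxy)-3-[(1E)-3-hydroxy-3-methylbut-1-en-1-yl]phenyl}-3-oxoprop-1-en-1-yl]phenyl acetate | CC(=O)Oc1ccc(/C=C/C(=O)c2ccc(OC(C)=O)c(/C=C/C(C)(C)O)c2OC(C)=O)cc1
F4 | step 12 | 4-[(1E)-3-{2,4-bis(acetyloxy)-3-[(1R,5R,6S)-5-[2,4-bis(prop-2-en-1-yloxy)phenyl]-6-[2-hydroxy-3-(3-methylbut-2-en-1-yl)-4-(prop-2-en-1-yloxy)benzoyl]-3-methylcyclohex-2-en-1-yl]phenyl}-3-oxoprop-1-en-1-yl]phenyl acetate (mirror image of 20) | CC(C)=CCc1c(OCC=C)ccc(C(=O)[C@@H]2[C@H](c3c(OC(C)=O)ccc(C(=O)/C=C/c4ccc(OC(C)=O)cc4)c3OC(C)=O)C=C(C)C[C@H]2c2ccc(OCC=C)cc2OCC=C)c1O
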